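| setting | theta | epsilon | eta | flask |
|---|---|---|---|---|
| left-handed substrate | 0.74 M | 1.7 M | 1.1 M | 1.1 M |
| right-handed substrate | 0.74 M | 1.7 M | 1.1 M | 1.1 M |
| gas | 41 mM (held) | 41 mM (held) | 41 mM (held) | 41 mM (held) |
| racemization catalyst | 5.5 mM | 5.5 mM | 11 mM | 5.5 mM |
| remark | run made earlier | run made earlier | run made earlier |  |
| time |  |  |  | 8.0 h |

- theta (time / h: left-handed product / %, right-handed product / %): 1.00: 33, 9; 2.50: 54, 15; 3.00: 61, 20; 5.00: 69, 24; 6.00: 69, 25; 8.00: 71, 27
- epsilon (time / h: left-handed product / %, right-handed product / %): 0.667: 17, 6; 1.00: 31, 5; 1.33: 29, 7; 2.50: 51, 10; 3.00: 53, 15; 5.00: 67, 20; 8.00: 73, 24
- eta (time / h: left-handed product / %, right-handed product / %): 0.667: 22, 6; 1.33: 39, 9; 2.50: 58, 15; 4.00: 69, 17; 8.00: 77, 22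

(readings scatter by 2 percentage points)

- reagent is single-handed; left-handed substrate and right-handed substrate are mirror images of each other, charged as a racemate, each of them at the stated concentration
- at the start none of the gas is in solution
- an excess is the difference of the two amounts in percent of their sum
- an excess is below zero if the other one leads
- the handed part of reagent does not stay in what it makes, so the products of the two hands are mirror images too

- left-handed product and right-handed product together, in percent of the left-handed substrate and right-handed substrate charged together, at 8.0 h
- excess of left-handed product over right-handed product in the product at 8.0 h
- whether the exchange between left-handed substrate and right-handed substrate keeps pace with the reaction: how far the product's excess at 8.0 h gets from its value without exchange to its value with instant exchange (above 80% keeps pace, below 20% hardly takes part, else lags behind)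

The ratio of left-handed to right-handed product in the first eta readings, 3.67 and then 4.33, is a rough reading given the scatter of 2 percentage points, and from it we take the selectivity factor, the ratio of the two rate constants, as 5.00.

Take the main step first. The reagent turns each substrate into its own product, so the product excess starts at a ceiling of 66.7%, the value that instant exchange holds throughout, but at full conversion each hand has given its whole charge and the excess falls to zero.

Now add the exchange. Each portion of right-handed substrate turned into left-handed counts twice in the excess, and the amount turned grows with the gap [right-handed substrate] − [left-handed substrate] summed over time. The exchange also narrows that gap, so the first answer must be put back in. For fixed loss constants at full conversion, going round until nothing changes gives a share of the ceiling equal to the exchange number divided by itself plus 1 minus the ceiling squared, where the exchange number is 4 times the exchange rate constant over the sum of the two loss constants.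

Last comes the reagent supply from the held gas, which makes those loss constants shift, so we read the number from eta, whose loading matches this flask's. Eta's excess of 55.6% is a share of 83.3%, which gives 2.78. Eta has twice the flask's catalyst, so the flask has 1.39, and this exchange number gives a share of 71.4% and an excess of 47.6%. That share lies below 80% and above 20%, so we say the exchange lags behind. For the yield we commit to about eta's 99.0%.

The forecast gives 97.5%, 48% and lags behind, holding that “exchange relative to reaction improves with loading”.

The flask gives 98.4% and 46.8%, and its exchange lags behind, at 62% of the way. At 8.00 h the right-handed substrate still leads what is left of the two by 59.0%, so the gap has not closed. Read backwards through our ceiling, the flask's excess gives an exchange number of 1.31, against the 1.39 scaled from eta.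

    reagent + left-handed substrate → left-handed product (k = 0.0140 M⁻¹ s⁻¹)
    reagent + right-handed substrate → right-handed product (k = 0.00240 M⁻¹ s⁻¹)
    left-handed substrate + racemization catalyst ⇌ right-handed substrate + racemization catalyst, rate k3*[racemization catalyst]*[left-handed substrate] forward; the back reaction follows from the equilibrium constant (k = 0.0180 M⁻¹ s⁻¹)
    2 reagent → self-condensation product (k = 0.0590 M⁻¹ s⁻¹)
    gas ⇌ reagent, rate k5*(csat - [reagent]) (kL = 0.0120 s⁻¹)

With the catalyst cut to 0.0033 M, the same flask has an exchange number of 0.833, which gives an excess of 40.0%. The computed neighbour gives 38.2% at a yield of 97.4%.

The readings are simulated from invented constants; noise was put on by code.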